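(The earlier runs and the new flask were computed for substances that don't exist.)

**The question.** Which of isomer of the product and target is ahead in the flask at 4.0 min, and by what share? The ash run is this same flask, followed so far.

| flask | substrate | reagent | other conformer | remark | time |
|---|---|---|---|---|---|
| ash | 0.010 M | 8 mM | 2.5 mM | the very flask that is asked about, followed so far |  |
| maple | 0.010 M | 4 mM | 2.5 mM | run made earlier |  |
| flask | 0.010 M | 8.00 mM | 2.50 mM |  | 4.0 min |

- ash (time / s: isomer of the product / %, target / %, substrate / %): 15.0: 2, 4, 61; 30.0: 12, 5, 47; 50.0: 18, 6, 31; 60.0: 17, 3, 32; 80.0: 20, 3, 26; 90.0: 23, 4, 26; 120: 25, 1, 23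
- maple (time / min: isomer of the product / %, target / %, substrate / %): 0.500: 5, 1, 53; 1.00: 8, 1, 49; 1.50: 13, 2, 43; 2.50: 22, 2, 34; 3.00: 17, 2, 33; 4.00: 18, 0, 32

(readings scatter by 2 percentage points)

* share of isomer of the product in isomer of the product plus target at 1.2 s
* share of isomer of the product in isomer of the product plus target at 4.0 min
* which of isomer of the product and target there is more of at 4.0 min

- a species is counted by the substrate in it: one side product counts as two
- steps thought possible: substrate <-> other conformer; substrate + reagent -> target; reagent + other conformer -> isomer of the product; substrate + target -> side product

**Hold-down ratio.** Target is made from substrate and reagent, and it is lost to substrate. Substrate stands in both steps, so it cancels where they balance (a steady state). The hold-down ratio, target over reagent left, both in percent of the charged substrate and other conformer, then stays roughly constant.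

**Reading it.** The ash readings from 60.0 s on average 2.75% target, 21.2% isomer and 26.8% substrate. Other conformer is unread, so this reckoning guesses it equal to substrate. The rest of the pool is side product. Each isomer and target took one reagent, and each side product counts as two but holds one target already made. So this reckoning leaves 28.7% reagent, and the ratio read from it is 0.0957. With a scatter of 2 percentage points, it is rough.

**Late share.** At 120 s the same balance leaves 24.0% reagent. No listed step removes isomer, and this reckoning expects reagent to fall further, so it puts the late share above 91.6%. This reckoning has isomer ahead. It offers no share for 1.2 s, so close to the start.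

**The forecast.** It gives 35% early and 96% late, the late share above this reckoning's estimate, with isomer of the product ahead. Of target it says: “its near-steady level tracks the remaining reagent”.

**The flask.** The flask gives shares of 40.6% at 1.2 s and 97.3% at 4.0 min, with 29.9% isomer against 0.835% target at 4.0 min.

    substrate ⇌ other conformer (K = 0.670, k = 0.0180 s⁻¹)
    substrate + reagent → target (k = 0.980 M⁻¹ s⁻¹)
    reagent + other conformer → isomer of the product (k = 2.40 M⁻¹ s⁻¹)
    substrate + target → side product (k = 14.0 M⁻¹ s⁻¹)

**Why target stays low.** The loss of substrate with target has the largest single effect on the late share: without that step the share is 53.9%, not 97.3%. The ratio and the reagent left in this flask at 4.00 min, 15.2% of its charge, give 0.932% target, and the flask holds 0.835%. A neighbour charged with 0.0025 M of substrate keeps 54.5% of its reagent at 4.00 min. The same ratio gives it 8.34% target, and that neighbour holds 6.93%.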